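**Plan**

Ring A is the methoxyquinone (C1=O, C2–OMe, C3–H, C4=O, C5–O–aryl, C6–CH2CH2), ring B the para-phenylene, ring C the phenol ring and ring D the meta-phenylene.
Retrosynthesis: the quinone is unveiled last from a tribenzyl ether. The 18-membered ring is cut at the bond between the ethano CH2 and the ring B carbon para to the diaryl ether oxygen. The chain is then cut at the ring A O–ring D ether, the ring C/ring D ethano bridge and the ring B O–ring C ether.
Enabling feature: that ring B carbon can carry Br, and the CH2 next to it is the terminal carbon of a vinyl group on C6 of ring A. The vinyl comes from an aldehyde that the C5 phenol oxygen itself directs into the flanked C6 position, so hydroboration and an intramolecular B-alkyl Suzuki–Miyaura coupling close the ring and deliver the saturated bridge at once.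
Forward: ring A salicylaldehyde (four steps from methoxyhydroquinone); rings B, C and D joined by Chan–Lam coupling, Horner–Wadsworth–Emmons olefination and diimide reduction; Ullmann union with ring A; methylenation; macrocyclization; global debenzylation and oxidation.
Stereochemistry: the target has no stereocentre; the only stereo-element on the way, the E alkene of compound 14, is erased by reduction.

Key step: step 11

Remark: the 18-membered ring is taken as conformationally mobile, so no atropisomerism has to be controlled.

**Route**

Step 1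
Reactants: 1 methoxyhydroquinone (2-methoxybenzene-1,4-diol)
Product: 2 1,4-bis(benzyloxy)-2-methoxybenzene
Conditions: BnBr, K2CO3, DMF, 60 °C, N2
Reagents that add atoms: benzyl bromide, BrCc1ccccc1
Why: Williamson etherification of both phenoxide oxygens with a reactive benzylic halide should proceed cleanly under inert gas.

Step 2
Reactants: 2 1,4-bis(benzyloxy)-2-methoxybenzene
Product: 4 2,5-bis(benzyloxy)-4-methoxybenzaldehyde, via iminium chloride 3 (not isolated)
Conditions: POCl3, DMF, 0 → 70 °C; then H2O
Reagents that add atoms: N,N-dimethylformamide, CN(C)C=O; water, O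
Why: Vilsmeier–Haack formylation should go to the position para to the methoxy group and ortho to a benzyloxy group, the most activated and least hindered site, as with 1,2,4-trialkoxybenzenes in general.

Step 3
Reactants: 4 2,5-bis(benzyloxy)-4-methoxybenzaldehyde
Product: 6 2,5-bis(benzyloxy)-4-methoxyphenol, via aryl formate 5 (not isolated)
Conditions: mCPBA, CH2Cl2, 0 °C → rt; then K2CO3 (cat.), MeOH, rt
Reagents that add atoms: meta-chloroperoxybenzoic acid, OOC(=O)c1cccc(Cl)c1
Why: Baeyer–Villiger (Dakin-type) oxidation of an electron-rich benzaldehyde should proceed by aryl migration to the formate, which methanolysis cleaves to the phenol.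

Step 4
Reactants: 6 2,5-bis(benzyloxy)-4-methoxyphenol
Product: 8 3,6-bis(benzyloxy)-2-hydroxy-5-methoxybenzaldehyde, via salicyl alcohol 7 (not isolated)
Conditions: MgCl2, Et3N, (CH2O)n, MeCN, reflux; then 1 M HCl
Reagents that add atoms: paraformaldehyde (as formaldehyde), C=O
Why: Casnati–Skattebøl ortho-formylation should deliver formaldehyde from the magnesium phenoxide only to the single free ortho position, and a second formaldehyde oxidizes the hydroxymethyl group by hydride transfer.

Step 5
Reactants: 9 4-(benzyloxy)-3-hydroxybenzaldehyde; 10 4-bromophenylboronic acid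
Product: 11 4-(benzyloxy)-3-(4-bromophenoxy)benzaldehyde
Conditions: Cu(OAc)2 (cat.), pyridine, 4 Å MS, CH2Cl2, O2, rt
Reagents that add atoms: none
Why: Chan–Lam oxidative O-arylation runs at room temperature and should leave the aryl bromide, the aldehyde and the benzyl ether untouched.

Step 6
Reactants: 12 3-iodobenzyl bromide
Product: 13 diethyl (3-iodobenzyl)phosphonate
Conditions: P(OEt)3, neat, 130 °C
Reagents that add atoms: triethyl phosphite, CCOP(OCC)OCC
Why: Michaelis–Arbuzov reaction should take place at the benzylic bromide only, the aryl iodide being inert to the phosphite.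

Step 7
Reactants: 11 4-(benzyloxy)-3-(4-bromophenoxy)benzaldehyde; 13 diethyl (3-iodobenzyl)phosphonate
Product: 14 (E)-1-(benzyloxy)-2-(4-bromophenoxy)-4-[2-(3-iodophenyl)ethenyl]benzene
Conditions: KOtBu, THF, 0 °C → rt
Reagents that add atoms: none
Why: Horner–Wadsworth–Emmons olefination of a non-enolizable aldehyde with a benzylic phosphonate anion should give the E stilbene, whose geometry is of no consequence because the alkene is reduced next.

Step 8
Reactants: 14 (E)-1-(benzyloxy)-2-(4-bromophenoxy)-4-[2-(3-iodophenyl)ethenyl]benzene
Product: 15 1-(benzyloxy)-2-(4-bromophenoxy)-4-[2-(3-iodophenyl)ethyl]benzene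
Conditions: TsNHNH2, NaOAc, THF/H2O, reflux
Reagents that add atoms: none
Why: diimide reduction should transfer two hydrogens to the alkene in a concerted way and, unlike catalytic hydrogenation, spare the C–I and C–Br bonds and the benzyl ether.

Step 9
Reactants: 8 3,6-bis(benzyloxy)-2-hydroxy-5-methoxybenzaldehyde; 15 1-(benzyloxy)-2-(4-bromophenoxy)-4-[2-(3-iodophenyl)ethyl]benzene
Product: 16 3,6-bis(benzyloxy)-2-[3-(2-{4-(benzyloxy)-3-(4-bromophenoxy)phenyl}ethyl)phenoxy]-5-methoxybenzaldehyde
Conditions: CuI (cat.), picolinic acid (cat.), K3PO4, DMSO, 90 °C, Ar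
Reagents that add atoms: none
Why: Ullmann-type diaryl ether synthesis with a picolinate ligand tolerates ortho-substituted phenols, and monovalent copper should activate the aryl iodide much faster than the aryl bromide, so the ring B bromide is kept for the ring closure.

Step 10
Reactants: 16 the aldehyde of step 9
Product: 17 1,4-bis(benzyloxy)-2-[3-(2-{4-(benzyloxy)-3-(4-bromophenoxy)phenyl}ethyl)phenoxy]-5-methoxy-3-vinylbenzene
Conditions: Ph3PCH3Br, KOtBu, THF, 0 °C → rt
Reagents that add atoms: methyltriphenylphosphonium bromide, C[P+](c1ccccc1)(c1ccccc1)c1ccccc1.[Br-]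
Why: Wittig methylenation with the small unstabilized ylide should convert even a doubly ortho-substituted benzaldehyde into the styrene without touching the aryl bromide.

Step 11
Reactants: 17 the bromo-styrene of step 10
Product: 19 tribenzyl-protected macrocycle (the 18-membered ring of the target with ring A as a 1,4-bis(benzyloxy)-2-methoxybenzene and the ring C hydroxyl as benzyl ether), via alkylborane 18 (not isolated)
Conditions: 9-BBN, THF, rt; then slow addition to Pd(dppf)Cl2 (cat.), AsPh3, Cs2CO3, DMF/THF/H2O, 60 °C, about 1 mM
Reagents that add atoms: none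
Why: 9-BBN should add to the vinyl group of ring A with boron on the terminal carbon; zerovalent palladium then inserts into the C–Br bond of ring B, the base-activated primary alkyl borate transmetalates to the aryl complex of divalent palladium, and reductive elimination forms the CH2–aryl bond. The closest known reaction type is the intramolecular B-alkyl Suzuki–Miyaura macrocyclization used for cyclophane-type macrocycles. The 18-membered ring closes end to end by reductive elimination from a 19-membered palladacycle, a macrocyclization to which the Baldwin terms do not apply. No stereocentre is formed. The step needs anti-Markovnikov hydroboration, which the bulk of 9-BBN at a terminal alkene secures. It also needs ring closure to win over chain growth, which slow addition at high dilution secures, helped by the bent diaryl ether and bibenzyl hinges and by the presence of only one C–Br bond and one alkene in 17.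

Step 12
Reactants: 19 tribenzyl-protected macrocycle
Product: 21 target quinone CNP0332646.0, via hydroquinone 20 (not isolated)
Conditions: H2, Pd/C, EtOAc, rt; filter; then Ag2O, MgSO4, EtOAc, rt
Reagents that add atoms: none
Why: hydrogenolysis should remove all three benzyl ethers, and silver oxide should oxidize the electron-rich 1,4-hydroquinone of ring A to the quinone far faster than the isolated ring C phenol; a non-nucleophilic solvent protects the aryloxy-quinone from addition–elimination.

**Compound list**

1 | methoxyhydroquinone (2-methoxybenzene-1,4-diol) | COc1cc(O)ccc1O | starting material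
2 | 1,4-bis(benzyloxy)-2-methoxybenzene | COc1cc(OCc2ccccc2)ccc1OCc1ccccc1 | intermediate
3 | N-[2,5-bis(benzyloxy)-4-methoxybenzylidene]-N-methylmethanaminium chloride | COc1cc(OCc2ccccc2)c(C=[N+](C)C)cc1OCc1ccccc1.[Cl-] | intermediate (not isolated)
4 | 2,5-bis(benzyloxy)-4-methoxybenzaldehyde | COc1cc(OCc2ccccc2)c(C=O)cc1OCc1ccccc1 | intermediate
5 | 2,5-bis(benzyloxy)-4-methoxyphenyl formate | COc1cc(OCc2ccccc2)c(OC=O)cc1OCc1ccccc1 | intermediate (not isolated)
6 | 2,5-bis(benzyloxy)-4-methoxyphenol | COc1cc(OCc2ccccc2)c(O)cc1OCc1ccccc1 | intermediate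
7 | 3,6-bis(benzyloxy)-2-(hydroxymethyl)-4-methoxyphenol | COc1cc(OCc2ccccc2)c(O)c(CO)c1OCc1ccccc1 | intermediate (not isolated)
8 | 3,6-bis(benzyloxy)-2-hydroxy-5-methoxybenzaldehyde | COc1cc(OCc2ccccc2)c(O)c(C=O)c1OCc1ccccc1 | intermediate
9 | 4-(benzyloxy)-3-hydroxybenzaldehyde | O=Cc1ccc(OCc2ccccc2)c(O)c1 | starting material
10 | 4-bromophenylboronic acid | OB(O)c1ccc(Br)cc1 | starting material
11 | 4-(benzyloxy)-3-(4-bromophenoxy)benzaldehyde | O=Cc1ccc(OCc2ccccc2)c(Oc2ccc(Br)cc2)c1 | intermediate
12 | 3-iodobenzyl bromide | BrCc1cccc(I)c1 | starting material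
13 | diethyl (3-iodobenzyl)phosphonate | CCOP(=O)(OCC)Cc1cccc(I)c1 | intermediate
14 | (E)-1-(benzyloxy)-2-(4-bromophenoxy)-4-[2-(3-iodophenyl)ethenyl]benzene | Ic1cccc(/C=C/c2ccc(OCc3ccccc3)c(Oc3ccc(Br)cc3)c2)c1 | intermediate
15 | 1-(benzyloxy)-2-(4-bromophenoxy)-4-[2-(3-iodophenyl)ethyl]benzene | Ic1cccc(CCc2ccc(OCc3ccccc3)c(Oc3ccc(Br)cc3)c2)c1 | intermediate
16 | 3,6-bis(benzyloxy)-2-[3-(2-{4-(benzyloxy)-3-(4-bromophenoxy)phenyl}ethyl)phenoxy]-5-methoxybenzaldehyde | COc1cc(OCc2ccccc2)c(Oc2cccc(CCc3ccc(OCc4ccccc4)c(Oc4ccc(Br)cc4)c3)c2)c(C=O)c1OCc1ccccc1 | intermediate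
17 | 1,4-bis(benzyloxy)-2-[3-(2-{4-(benzyloxy)-3-(4-bromophenoxy)phenyl}ethyl)phenoxy]-5-methoxy-3-vinylbenzene | COc1cc(OCc2ccccc2)c(Oc2cccc(CCc3ccc(OCc4ccccc4)c(Oc4ccc(Br)cc4)c3)c2)c(C=C)c1OCc1ccccc1 | intermediate
18 | B-alkyl-9-borabicyclo[3.3.1]nonane from hydroboration of 17 at the terminal vinyl carbon | COc1cc(OCc2ccccc2)c(Oc2cccc(CCc3ccc(OCc4ccccc4)c(Oc4ccc(Br)cc4)c3)c2)c(CCB2C3CCCC2CCC3)c1OCc1ccccc1 | intermediate (not isolated)
19 | tribenzyl-protected macrocycle (ring A 1,4-bis(benzyloxy)-2-methoxy arene, ring C benzyl ether) | COc1cc(OCc2ccccc2)c2c(CCc3ccc(cc3)Oc3cc(ccc3OCc3ccccc3)CCc3cccc(c3)O2)c1OCc1ccccc1 | intermediate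
20 | macrocyclic hydroquinone (ring A 2-methoxy-1,4-diol, ring C free phenol) | COc1cc(O)c2c(CCc3ccc(cc3)Oc3cc(ccc3O)CCc3cccc(c3)O2)c1O | intermediate (not isolated)
21 | CNP0332646.0, the macrocyclic bis(bibenzyl) 2-methoxy-1,4-benzoquinone | COC1=CC(=O)C2=C(CCc3ccc(cc3)Oc3cc(ccc3O)CCc3cccc(c3)O2)C1=O | target

**Count**

Total steps: 12. Longest linear sequence: 8 steps (steps 1, 2, 3, 4, 9, 10, 11, 12).

**Steps most likely to fail**

Step 11. Intermolecular coupling may outrun ring closure and give oligomers, or the alkylborane may be lost by β-hydride elimination or protodeboronation before transmetalation. Fallback: from 17, an intramolecular Mizoroki–Heck reaction (Pd(OAc)2, P(o-tol)3, Et3N, DMF, 100 °C, high dilution) should join the arylpalladium species to the same terminal vinyl carbon and give the macrocyclic (E)-stilbene F1. Diimide reduction of F1 (TsNHNH2, NaOAc, THF/H2O, reflux) comes back to the route at 19.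

Step 9. C–O bond formation may be slow at the doubly ortho-substituted, chelating and weakly nucleophilic phenoxide, and the selectivity for iodide over bromide may erode if forcing conditions are needed. Fallback: from 15, oxidation at iodine (mCPBA, TsOH·H2O, MeCN) followed by 1,3,5-trimethoxybenzene should give the aryl(2,4,6-trimethoxyphenyl)iodonium tosylate F2; ring C offers only hindered or weakly activated positions, so the far more nucleophilic trimethoxybenzene should capture the trivalent iodine. Metal-free O-arylation of 8 with F2 (KOtBu, THF, rt) proceeds by ligand coupling at trivalent iodine with the electron-rich trimethoxyphenyl group staying on iodine, and comes back to the route at 16 without touching the bromide.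

Step 5. Protodeboronation and oxidative homocoupling of the boronic acid may outpace the C–O coupling. Fallback: from 9, an Ullmann-type coupling with 1-bromo-4-iodobenzene (CuI, N,N-dimethylglycine, Cs2CO3, dioxane, 90 °C), in which only the C–I bond should react, comes back to the route at 11 directly; no new compound is made (F0).

**Further compounds**

F1 | step 11 | macrocyclic (E)-stilbene, tribenzyl-protected (alkene between ring A and ring B) | COc1cc(OCc2ccccc2)c2c(/C=C/c3ccc(cc3)Oc3cc(ccc3OCc3ccccc3)CCc3cccc(c3)O2)c1OCc1ccccc1
F2 | step 9 | [3-(2-{4-(benzyloxy)-3-(4-bromophenoxy)phenyl}ethyl)phenyl](2,4,6-trimethoxyphenyl)iodonium 4-methylbenzenesulfonate | COc1cc(OC)c([I+]c2cccc(CCc3ccc(OCc4ccccc4)c(Oc4ccc(Br)cc4)c3)c2)c(OC)c1.Cc1ccc(cc1)S([O-])(=O)=O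
F0 | step 5 | none | none
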